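## Structural features

The target is an achiral diaryl ether in which two benzoic acid rings are joined through one oxygen; it has no stereocentre and no ring other than the two benzenes. Ring A is tetrasubstituted (C1 carboxyl, C2 aryloxy, C4 methoxy, C6 heptyl). Ring B is pentasubstituted (C1' carboxyl, C2' heptyl, C3' methoxy, C4' ether oxygen, C6' hydroxyl), with C5'–H as its only free position. Each carboxyl group sits between two ortho substituents, and the ring B acid is a 6-alkylsalicylic acid that loses CO2 in hot acid, so both acids are best uncovered last under neutral conditions. The real difficulty is the ether bond: the ring B oxygen is flanked by the C3' methoxy group and the ring A carbon is ortho to a doubly flanked carboxyl, a poor case for metal-mediated coupling of an aryl halide. A second difficulty is the contiguous heptyl–methoxy–oxygen array C2'–C3'–C4' of ring B, which electrophilic substitution of a resorcylate does not deliver and which is therefore built together with the ring. The key step uses the fact that the ether oxygen on C2 and the carboxyl carbon on C1 of ring A are neighbours, so both are added across the C1–C2 triple bond of 3-heptyl-5-methoxybenzyne. That aryne is released here from the silyl triflate carrying silicon on the future C2 and the sulfonate on the future C1; the isomer with the two groups exchanged gives the same aryne but would need bromination of 3-heptyl-5-methoxyphenol between hydroxyl and heptyl, where the position para to the hydroxyl competes, whereas the isomer used comes from 2-heptyl-4-methoxyphenol, which has only one open position ortho to the hydroxyl. The ring B phenol enters the key step as its silyl ether, so that fluoride frees the phenoxide without leaving an acidic proton in the flask.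

## Logic of the disconnections

**26 back to 25.** The two O–CH2Ph bonds on ring B (ether on the C6' oxygen, ester on the C1' carboxyl) are cut. Both fall in one neutral hydrogenolysis, so the decarboxylation-prone acid appears only at the end. The forward step must leave the diaryl ether and both arenes untouched, which mild hydrogenation over palladium does.

**25 back to 20, 9 and 21.** The C2–O bond and the C1–carboxyl bond of ring A are cut together. This removes the hindered ether coupling and the doubly flanked acid in one operation and leaves two fragments of similar size. In the forward direction 20 must be converted into 22 without a proton source, 9 must give 23, 22 must add to the aryne carbon remote from the heptyl group, and 24 must be captured by 21 faster than by any proton.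

**20 back to 19 and 18.** The O–CH2Ph bond on the C6' oxygen and the O–Si bond on the C4' oxygen are cut. The order of introduction follows the natural reactivity of 18: the free, more acidic C4' hydroxyl is silylated first, and the hydrogen-bonded C6' hydroxyl is then alkylated under neutral conditions that the silyl ether tolerates. The silyl group is not removed in a separate step, because it serves as the phenoxide source in the key step.

**18 back to 16.** Ring B is taken back to its dihydro form, a cyclic 1,3-dione. Only two hydrogens have to be removed in the forward step (through 17), and the methoxy group must stay in place.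

**16 back to 13 and 14.** The C1'–C2' bond (conjugate addition) and the C5'–C6' bond (Claisen closure through 15) are cut. This sets the heptyl, methoxy and two oxygen substituents in their final order from an acyclic enone and a malonate. The forward step demands conjugate addition to an enone whose reactivity is lowered by its alpha-methoxy group, which the irreversible ring closure to a stabilised dione enolate is meant to drive.

**13 back to 11 and 12, and 11 back to 10.** The C=C bond of 13 is cut by an olefination logic; the methoxy group is placed on the phosphonate carbon so that its position in 13 is unambiguous. The phosphonate 11 comes from 10 by formation of one C–O bond.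

**9 back to 6.** The C–Si bond and the O–S bond are cut. The bromine of 6 marks the carbon that receives silicon (through 7 and 8), so the regiochemistry of 9 is fixed by that of 6.

**6 back to 5, 4, 1 and 2.** The C–Br bond is cut ortho to the hydroxyl, the only open ortho position, the para position being blocked by methoxy. The heptyl chain is traced to a C=C bond formed from 1 and 2 (through 3). The forward olefination must tolerate a free phenol, which is handled by an excess of ylide.

## Other disconnections considered

**Alternative 1:** The cut runs through ring B itself, at the C1'–C6' bond. In the forward direction the squarate-derived cyclobutenone A1, which carries the ring A aryloxy group on C3 and a methoxy group and a trisubstituted alkenyl group on C4, is heated. It opens to a dienylketene, which closes by 6π electrocyclization and tautomerises to the phenol A2.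
- In its favour: every substituent position of ring B is fixed by the connectivity of A1, so there is no site-selectivity question of the kind the aryne addition raises. On this point the alternative is the better plan. The conditions are neutral and thermal, the reaction class is well precedented (also better than an untested three-component coupling), and the ether bond is made early by addition–elimination on a squarate, which avoids a hindered aryl halide coupling just as the chosen plan does.
- Against it here: A2 carries the ring B carboxyl carbon as a silyl-protected CH2OH and the ring A acid as a tert-butyl ester. Desilylation, a two-stage oxidation next to a free electron-rich phenol and ester cleavage must follow, about four operations against one in the chosen plan. A1 also needs ordered additions to a squarate, a geometrically defined alkenyl-metal reagent and a separately made ring A phenol.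
- Comparison: structurally and mechanistically safer at the key step, clearly longer overall.

**Alternative 2:** The cut is the C1'–C2' bond of ring B. In the forward direction mild base makes the active methylene of the keto ester in the acyclic aryloxy enone A3 attack the heptyl ketone; loss of water and enolization give the phenol A4.
- In its favour: the conditions are mild, no oxidant is needed and the ring B substitution pattern follows from the chain (again better than steric control on an aryne). A4 is a bis(benzyl ester) with a free C6' phenol, so the end is a single hydrogenolysis, equal to the chosen plan.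
- Against it here: A3 is a vinylogous aryl ester next to an alpha-methoxy ketone. The ring A aryloxide is a leaving group towards any nucleophile, including the enolate oxygen of the keto ester (pyranone formation). The double bond must also hold the geometry that brings the two arms together, and the polycarbonyl chain and the ring A phenol each need their own synthesis.
- Comparison: equal end game, better intrinsic regiocontrol, but a fragile precursor and no saving in steps.

**Alternative 3:** The cut removes two bonds of ring A, C1–C2 and C5–C6. In the forward direction the 6-aryloxy-4-methoxy-2-pyrone A5 and benzyl dec-2-ynoate A6 undergo a thermal Diels–Alder reaction; the bridged lactone loses CO2 and leaves the arene A7.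
- In its favour: the orientation is electronically matched, since the nucleophilic C3 of the pyrone pairs with the beta carbon of the ynoate. This is better than the steric control of the chosen plan. The doubly flanked ester is formed without any substitution at a hindered aromatic carbon, and the end is one hydrogenolysis, equal to the chosen plan.
- Against it here: a beta-alkyl ynoate is a sluggish dienophile, so high temperatures are needed, at which the aryloxy pyrone (an acyl ketene acetal) may fragment or transfer its aryl group. A5 must be made from a 6-halo-4-methoxy-2-pyrone and the phenol unmasked from 20, so the whole ring B line of the chosen plan is still required.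
- Comparison: better regiocontrol and a known reaction class, similar step count, but harsher conditions on a more fragile intermediate.

Key step: step 11

Assumption (remark on the chemistry): the target has no stereocentre; alkenes 4 and 13 are used as E/Z mixtures and 11, 15, 16 and 17 as mixtures of stereoisomers, since all these elements are erased before the target.

## Route

Step 1
Reactants: 1 2-hydroxy-5-methoxybenzaldehyde; 2 hexyltriphenylphosphonium bromide
Product: 4 2-(hept-1-en-1-yl)-4-methoxyphenol (E/Z mixture), via hexylidenetriphenylphosphorane 3 (not isolated)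
Conditions: 2 (2.2 equiv), KOt-Bu (2.2 equiv), THF, 0 °C; then 1, 0 °C to rt
Reagents that add atoms: none
Why: Wittig olefination; one equivalent of ylide 3 is spent on the phenol proton and the excess unstabilised ylide olefinates the phenoxide aldehyde; the alkene geometry is irrelevant because step 2 saturates it.

Step 2
Reactants: 4 2-(hept-1-en-1-yl)-4-methoxyphenol
Product: 5 2-heptyl-4-methoxyphenol
Conditions: H2 (1 atm), Pd/C (10 wt %), EtOAc, rt
Reagents that add atoms: none
Why: Catalytic hydrogenation of a disubstituted styrenyl alkene; the aryl ether and phenol are inert under these conditions.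

Step 3
Reactants: 5 2-heptyl-4-methoxyphenol
Product: 6 2-bromo-6-heptyl-4-methoxyphenol
Conditions: NBS (1.0 equiv), i-Pr2NH (10 mol %), CH2Cl2, 0 °C, dark
Reagents that add atoms: N-bromosuccinimide, O=C1CCC(=O)N1Br
Why: Electrophilic aromatic bromination directed by the hydroxyl group; the para position is blocked by methoxy and one ortho position by heptyl, so only C6 is open, and the amine-mediated ortho-selective protocol in dry solvent avoids oxidation to a quinone.

Step 4
Reactants: 6 2-bromo-6-heptyl-4-methoxyphenol
Product: 9 2-heptyl-4-methoxy-6-(trimethylsilyl)phenyl trifluoromethanesulfonate, via aryl trimethylsilyl ether 7 (not isolated), via lithium silylphenoxide 8 (not isolated)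
Conditions: HMDS, THF, 65 °C, then concentrate; n-BuLi (1.1 equiv), THF, −78 °C; Tf2O (1.2 equiv), −78 °C to rt
Reagents that add atoms: hexamethyldisilazane, C[Si](C)(C)N[Si](C)(C)C; trifluoromethanesulfonic anhydride, O=S(=O)(OS(=O)(=O)C(F)(F)F)C(F)(F)F
Why: Standard one-flask route to ortho-silylaryl triflates: O-silylation, bromine–lithium exchange, retro-Brook shift of silicon from oxygen to the lithiated carbon, and triflation of the resulting phenoxide 8; the bromine of 6 fixes where silicon ends up.

Step 5
Reactants: 10 dimethyl (1-diazo-2-oxopropyl)phosphonate
Product: 11 dimethyl (1-methoxy-2-oxopropyl)phosphonate (racemic)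
Conditions: MeOH (5 equiv), Rh2(OAc)4 (1 mol %), 1,2-dichloroethane, 70 °C
Reagents that add atoms: methanol, CO
Why: Rhodium carbenoid O–H insertion into methanol; it places the methoxy group on the phosphonate carbon and so defines the later position of the ring B methoxy group.

Step 6
Reactants: 11 dimethyl (1-methoxy-2-oxopropyl)phosphonate; 12 octanal
Product: 13 3-methoxyundec-3-en-2-one (E/Z mixture)
Conditions: NaH (1.05 equiv), THF, 0 °C; then 12, 0 °C to rt
Reagents that add atoms: none
Why: Horner–Wadsworth–Emmons olefination of an aliphatic aldehyde with an alpha-alkoxy keto phosphonate; both alkene isomers serve in step 7.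

Step 7
Reactants: 13 3-methoxyundec-3-en-2-one; 14 dibenzyl malonate
Product: 16 benzyl 6-heptyl-5-methoxy-2,4-dioxocyclohexane-1-carboxylate (stereoisomer/tautomer mixture), via Michael adduct 15 (not isolated)
Conditions: 14 (1.1 equiv), KOt-Bu (1.2 equiv), t-BuOH/THF, rt to 65 °C; then 1 M HCl
Reagents that add atoms: none
Why: Michael addition followed by Claisen (Dieckmann-type) closure, the classical route to dihydroresorcylates from an enone and a malonate; the malonate carbon bonds to the heptyl-bearing beta carbon and the methyl ketone closes onto one benzyl ester, the stable dione enolate being the thermodynamic sink, and tert-butoxide in tert-butanol avoids ester exchange.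

Step 8
Reactants: 16 benzyl 6-heptyl-5-methoxy-2,4-dioxocyclohexane-1-carboxylate
Product: 18 benzyl 2-heptyl-4,6-dihydroxy-3-methoxybenzoate, via 3-bromo dione 17 (not isolated)
Conditions: Br2 (1.0 equiv), DMF, 0 °C; then 70 °C
Reagents that add atoms: none
Why: Bromination–dehydrobromination aromatization of a 2,4-dioxocyclohexanecarboxylate, as used for olivetolate-type esters; the dione enol is brominated faster than the product and loss of two HBr gives the resorcylate with the methoxy group retained.

Step 9
Reactants: 18 benzyl 2-heptyl-4,6-dihydroxy-3-methoxybenzoate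
Product: 19 benzyl 4-[(tert-butyldimethylsilyl)oxy]-2-heptyl-6-hydroxy-3-methoxybenzoate
Conditions: TBSCl (1.05 equiv), imidazole, CH2Cl2, 0 °C
Reagents that add atoms: tert-butyldimethylsilyl chloride, CC(C)(C)[Si](C)(C)Cl
Why: Selective silylation of the more acidic C4' hydroxyl; the C6' hydroxyl is held in a hydrogen bond to the ester and is much less reactive.

Step 10
Reactants: 19 benzyl 4-[(tert-butyldimethylsilyl)oxy]-2-heptyl-6-hydroxy-3-methoxybenzoate
Product: 20 benzyl 6-(benzyloxy)-4-[(tert-butyldimethylsilyl)oxy]-2-heptyl-3-methoxybenzoate
Conditions: BnOH (1.5 equiv), PPh3 (1.5 equiv), DIAD (1.5 equiv), THF, 0 °C to rt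
Reagents that add atoms: benzyl alcohol, OCc1ccccc1
Why: Mitsunobu etherification of the salicylate hydroxyl; the neutral conditions leave the aryl silyl ether intact, which carbonate bases in polar solvents would not.

Step 11
Reactants: 20 benzyl 6-(benzyloxy)-4-[(tert-butyldimethylsilyl)oxy]-2-heptyl-3-methoxybenzoate; 9 2-heptyl-4-methoxy-6-(trimethylsilyl)phenyl trifluoromethanesulfonate; 21 carbon dioxide
Product: 25 2-[5-(benzyloxy)-4-[(benzyloxy)carbonyl]-3-heptyl-2-methoxyphenoxy]-6-heptyl-4-methoxybenzoic acid, via potassium phenoxide 22 (not isolated), via 3-heptyl-5-methoxybenzyne 23 (not isolated), via aryl anion 24 (not isolated)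
Conditions: 20, KF (4 equiv), 18-crown-6 (4 equiv), THF, rt; then CO2 (1 atm), 0 °C, slow addition of 9 (1.3 equiv), 0 °C to rt; 1 M HCl work-up
Reagents that add atoms: none
Why: Proposed new method: fluoride first cleaves the O–Si bond of 20 to give the phenoxide 22 and then attacks silicon of 9, so that triflate leaves and aryne 23 forms; 22 adds to the aryne carbon remote from the heptyl group, and the aryl anion 24 created on the carbon next to heptyl is carboxylated by 21. The closest known reactions are the three-component union of arynes, amines and CO2 to anthranilic acids and the fluoride-triggered O-arylation of phenols by arynes. No ring is closed and no stereocentre is formed. Protonation of 24 is suppressed by design: the phenol enters as a silyl ether, THF replaces the more acidic acetonitrile, and the fluoride source is anhydrous crown-complexed KF. The step needs site selectivity on an unsymmetrical aryne, and this rests on sterics: the heptyl group flanks one aryne carbon and the methoxy-flanked, ion-paired phenoxide is bulky, whereas the ring A methoxy group (meta to the attacked carbon) gives no help and may exert a slight opposing inductive pull. A minor regioisomeric acid is therefore expected and is to be separated by chromatography. Slow addition of 9 keeps the aryne concentration low so that the product carboxylate and 24 do not consume a second aryne. The ring B ester is para to the attacking oxygen, so the xanthone-type closure open to salicylate oxygens cannot occur.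

Step 12
Reactants: 25 2-[5-(benzyloxy)-4-[(benzyloxy)carbonyl]-3-heptyl-2-methoxyphenoxy]-6-heptyl-4-methoxybenzoic acid
Product: 26 2-(4-carboxy-3-heptyl-5-hydroxy-2-methoxyphenoxy)-6-heptyl-4-methoxybenzoic acid (target)
Conditions: H2 (1 atm), Pd/C (10 wt %), EtOAc/MeOH, rt
Reagents that add atoms: none
Why: Hydrogenolysis of the benzyl ether and the benzyl ester in one neutral operation; the diaryl ether, the methyl ethers and the free acids are stable, and the salicylic acid is never exposed to hot acid.

## Compound list

1 | 2-hydroxy-5-methoxybenzaldehyde | COc1ccc(O)c(C=O)c1 | starting material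
2 | hexyltriphenylphosphonium bromide | CCCCCC[P+](c1ccccc1)(c1ccccc1)c1ccccc1.[Br-] | starting material
3 | hexylidenetriphenylphosphorane | CCCCCC=P(c1ccccc1)(c1ccccc1)c1ccccc1 | intermediate
4 | 2-(hept-1-en-1-yl)-4-methoxyphenol (E/Z mixture) | CCCCCC=Cc1cc(OC)ccc1O | intermediate
5 | 2-heptyl-4-methoxyphenol | CCCCCCCc1cc(OC)ccc1O | intermediate
6 | 2-bromo-6-heptyl-4-methoxyphenol | CCCCCCCc1cc(OC)cc(Br)c1O | intermediate
7 | (2-bromo-6-heptyl-4-methoxyphenoxy)trimethylsilane | CCCCCCCc1cc(OC)cc(Br)c1O[Si](C)(C)C | intermediate
8 | lithium 2-heptyl-4-methoxy-6-(trimethylsilyl)phenoxide | CCCCCCCc1cc(OC)cc([Si](C)(C)C)c1[O-].[Li+] | intermediate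
9 | 2-heptyl-4-methoxy-6-(trimethylsilyl)phenyl trifluoromethanesulfonate | CCCCCCCc1cc(OC)cc([Si](C)(C)C)c1OS(=O)(=O)C(F)(F)F | intermediate
10 | dimethyl (1-diazo-2-oxopropyl)phosphonate | CC(=O)C(=[N+]=[N-])P(=O)(OC)OC | starting material
11 | dimethyl (1-methoxy-2-oxopropyl)phosphonate (racemic) | CC(=O)C(OC)P(=O)(OC)OC | intermediate
12 | octanal | CCCCCCCC=O | starting material
13 | 3-methoxyundec-3-en-2-one (E/Z mixture) | CCCCCCCC=C(OC)C(C)=O | intermediate
14 | dibenzyl malonate | O=C(CC(=O)OCc1ccccc1)OCc1ccccc1 | starting material
15 | dibenzyl 2-(3-methoxy-2-oxoundecan-4-yl)malonate (diastereomer mixture) | CCCCCCCC(C(OC)C(C)=O)C(C(=O)OCc1ccccc1)C(=O)OCc1ccccc1 | intermediate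
16 | benzyl 6-heptyl-5-methoxy-2,4-dioxocyclohexane-1-carboxylate (stereoisomer/tautomer mixture) | CCCCCCCC1C(OC)C(=O)CC(=O)C1C(=O)OCc1ccccc1 | intermediate
17 | benzyl 3-bromo-6-heptyl-5-methoxy-2,4-dioxocyclohexane-1-carboxylate (stereoisomer mixture) | CCCCCCCC1C(OC)C(=O)C(Br)C(=O)C1C(=O)OCc1ccccc1 | intermediate
18 | benzyl 2-heptyl-4,6-dihydroxy-3-methoxybenzoate | CCCCCCCc1c(OC)c(O)cc(O)c1C(=O)OCc1ccccc1 | intermediate
19 | benzyl 4-[(tert-butyldimethylsilyl)oxy]-2-heptyl-6-hydroxy-3-methoxybenzoate | CCCCCCCc1c(OC)c(O[Si](C)(C)C(C)(C)C)cc(O)c1C(=O)OCc1ccccc1 | intermediate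
20 | benzyl 6-(benzyloxy)-4-[(tert-butyldimethylsilyl)oxy]-2-heptyl-3-methoxybenzoate | CCCCCCCc1c(OC)c(O[Si](C)(C)C(C)(C)C)cc(OCc2ccccc2)c1C(=O)OCc1ccccc1 | intermediate
21 | carbon dioxide | O=C=O | starting material
22 | potassium 5-(benzyloxy)-4-[(benzyloxy)carbonyl]-3-heptyl-2-methoxyphenoxide | CCCCCCCc1c(OC)c([O-])cc(OCc2ccccc2)c1C(=O)OCc1ccccc1.[K+] | intermediate
23 | 3-heptyl-5-methoxy-1,2-didehydrobenzene (3-heptyl-5-methoxybenzyne) | CCCCCCCC1=CC(OC)=CC#C1 | intermediate
24 | potassium 2-[5-(benzyloxy)-4-[(benzyloxy)carbonyl]-3-heptyl-2-methoxyphenoxy]-6-heptyl-4-methoxybenzen-1-ide | CCCCCCCc1cc(OC)cc(Oc2cc(OCc3ccccc3)c(C(=O)OCc3ccccc3)c(CCCCCCC)c2OC)[c-]1.[K+] | intermediate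
25 | 2-[5-(benzyloxy)-4-[(benzyloxy)carbonyl]-3-heptyl-2-methoxyphenoxy]-6-heptyl-4-methoxybenzoic acid | CCCCCCCc1cc(OC)cc(Oc2cc(OCc3ccccc3)c(C(=O)OCc3ccccc3)c(CCCCCCC)c2OC)c1C(=O)O | intermediate
26 | 2-(4-carboxy-3-heptyl-5-hydroxy-2-methoxyphenoxy)-6-heptyl-4-methoxybenzoic acid | CCCCCCCc1cc(OC)cc(Oc2cc(O)c(C(=O)O)c(CCCCCCC)c2OC)c1C(=O)O | target

## Step count and least certain steps

Total step count: 12. Longest linear sequence: 8 steps (steps 5 to 12); the ring A line contributes steps 1 to 4.

**Step 11 (key step).** The most likely failure is poor site selectivity in the addition of 22 to 23, because a primary alkyl group gives only a modest steric bias and the ring A methoxy group does not reinforce it. The second risk is loss of the carboxylation: protonation of 24 by adventitious water, reversible carbonate formation from 22 and 21 that slows the addition, or capture of a second aryne by the product carboxylate.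

The fallback uses known chemistry and fixes the regiochemistry by symmetry. It sets out from 20 and returns at 25.
- Desilylation of 20 with Bu4NF gives benzyl 6-(benzyloxy)-2-heptyl-4-hydroxy-3-methoxybenzoate F1.
- Separately, purchased 2,6-difluoro-4-methoxybenzaldehyde F2 is condensed with cyclohexylamine to N-cyclohexyl-1-(2,6-difluoro-4-methoxyphenyl)methanimine F3.
- Heptylmagnesium bromide displaces one ortho fluoride of F3 in an imine-directed, Meyers-type substitution to give N-cyclohexyl-1-(2-fluoro-6-heptyl-4-methoxyphenyl)methanimine F4.
- Acid hydrolysis of F4 gives 2-fluoro-6-heptyl-4-methoxybenzaldehyde F5.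
- Nucleophilic aromatic substitution of the aldehyde-activated fluoride of F5 by F1 (K2CO3, DMF, 100 °C) gives benzyl 6-(benzyloxy)-4-(2-formyl-3-heptyl-5-methoxyphenoxy)-2-heptyl-3-methoxybenzoate F6.
- Pinnick oxidation of F6 (NaClO2, NaH2PO4, 2-methyl-2-butene) gives 25.

**Step 7.** The most likely failure is sluggish conjugate addition, because the alpha-methoxy group donates into the enone and lowers its acceptor strength; competing deprotonation of the enone at its gamma position would then consume base.

The fallback reverses the polarity. It sets out from 12 and 14 and returns at 15.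
- Knoevenagel condensation of 12 with 14 (TiCl4, pyridine, THF) gives dibenzyl 2-octylidenemalonate F7.
- Methoxyacetone is converted (TMSCl, NaI, Et3N, MeCN) into 1-methoxy-2-(trimethylsilyloxy)prop-1-ene F8.
- Mukaiyama–Michael addition of F8 to F7 (TiCl4, CH2Cl2, −78 °C) gives 15 after aqueous work-up.
- Isolated 15 is then closed to 16 with KOt-Bu as in step 7.

**Step 8.** The most likely failures are cleavage of the benzyl ester by the HBr set free at 70 °C and further bromination of the electron-rich product at C5'.

The fallback avoids halogen and acid. It sets out from 16 and returns at 18.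
- Treatment of 16 with TMSOTf and Et3N gives benzyl 6-heptyl-5-methoxy-2,4-bis[(trimethylsilyl)oxy]cyclohexa-1,3-diene-1-carboxylate F9.
- DDQ dehydrogenates the cyclohexadiene F9 to benzyl 2-heptyl-3-methoxy-4,6-bis[(trimethylsilyl)oxy]benzoate F10.
- Mild aqueous acid removes both silyl groups of F10 and gives 18.

**Step 10.** The most likely failure is incomplete alkylation of the hindered, hydrogen-bonded hydroxyl under Mitsunobu conditions, with silyl loss or migration on prolonged reaction.

The fallback uses a base-stable temporary group. It sets out from 18 and returns at 22.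
- Selective allylation of the C4' hydroxyl of 18 (allyl bromide, K2CO3, acetone) gives benzyl 4-(allyloxy)-2-heptyl-6-hydroxy-3-methoxybenzoate F11.
- Benzylation of F11 (BnBr, K2CO3, DMF, 60 °C) gives benzyl 4-(allyloxy)-6-(benzyloxy)-2-heptyl-3-methoxybenzoate F12.
- Deallylation of F12 with Pd(PPh3)4 and morpholine gives the phenol F1 described under step 11.
- Deprotonation with KH in THF, which leaves only hydrogen gas behind, gives 22 for use in step 11.

## Further compounds

F1 | step 11 | benzyl 6-(benzyloxy)-2-heptyl-4-hydroxy-3-methoxybenzoate | CCCCCCCc1c(OC)c(O)cc(OCc2ccccc2)c1C(=O)OCc1ccccc1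
F2 | step 11 | 2,6-difluoro-4-methoxybenzaldehyde (purchased) | COc1cc(F)c(C=O)c(F)c1
F3 | step 11 | N-cyclohexyl-1-(2,6-difluoro-4-methoxyphenyl)methanimine | COc1cc(F)c(/C=N/C2CCCCC2)c(F)c1
F4 | step 11 | N-cyclohexyl-1-(2-fluoro-6-heptyl-4-methoxyphenyl)methanimine | CCCCCCCc1cc(OC)cc(F)c1/C=N/C1CCCCC1
F5 | step 11 | 2-fluoro-6-heptyl-4-methoxybenzaldehyde | CCCCCCCc1cc(OC)cc(F)c1C=O
F6 | step 11 | benzyl 6-(benzyloxy)-4-(2-formyl-3-heptyl-5-methoxyphenoxy)-2-heptyl-3-methoxybenzoate | CCCCCCCc1cc(OC)cc(Oc2cc(OCc3ccccc3)c(C(=O)OCc3ccccc3)c(CCCCCCC)c2OC)c1C=O
F7 | step 7 | dibenzyl 2-octylidenemalonate | CCCCCCCC=C(C(=O)OCc1ccccc1)C(=O)OCc1ccccc1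
F8 | step 7 | 1-methoxy-2-(trimethylsilyloxy)prop-1-ene (Z isomer drawn; geometry immaterial) | CO/C=C(/C)O[Si](C)(C)C
F9 | step 8 | benzyl 6-heptyl-5-methoxy-2,4-bis[(trimethylsilyl)oxy]cyclohexa-1,3-diene-1-carboxylate (stereoisomer mixture) | CCCCCCCC1C(OC)C(O[Si](C)(C)C)=CC(O[Si](C)(C)C)=C1C(=O)OCc1ccccc1
F10 | step 8 | benzyl 2-heptyl-3-methoxy-4,6-bis[(trimethylsilyl)oxy]benzoate | CCCCCCCc1c(OC)c(O[Si](C)(C)C)cc(O[Si](C)(C)C)c1C(=O)OCc1ccccc1
F11 | step 10 | benzyl 4-(allyloxy)-2-heptyl-6-hydroxy-3-methoxybenzoate | C=CCOc1cc(O)c(C(=O)OCc2ccccc2)c(CCCCCCC)c1OC
F12 | step 10 | benzyl 4-(allyloxy)-6-(benzyloxy)-2-heptyl-3-methoxybenzoate | C=CCOc1cc(OCc2ccccc2)c(C(=O)OCc2ccccc2)c(CCCCCCC)c1OC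
A1 | alternative 1 | tert-butyl 2-({3-[1-(tert-butyldimethylsilyloxy)dec-2-en-3-yl]-3-methoxy-4-oxocyclobut-1-en-1-yl}oxy)-6-heptyl-4-methoxybenzoate (racemic; alkene geometry not fixed) | CCCCCCCC(=CCO[Si](C)(C)C(C)(C)C)C1(OC)C(=O)C=C1Oc1cc(OC)cc(CCCCCCC)c1C(=O)OC(C)(C)C
A2 | alternative 1 | tert-butyl 2-[4-({[tert-butyl(dimethyl)silyl]oxy}methyl)-3-heptyl-5-hydroxy-2-methoxyphenoxy]-6-heptyl-4-methoxybenzoate | CCCCCCCc1c(CO[Si](C)(C)C(C)(C)C)c(O)cc(Oc2cc(OC)cc(CCCCCCC)c2C(=O)OC(C)(C)C)c1OC
A3 | alternative 2 | benzyl (4E)-5-{2-[(benzyloxy)carbonyl]-3-heptyl-5-methoxyphenoxy}-6-methoxy-3,7-dioxotetradec-4-enoate (racemic; the two carbonyl-bearing arms cis) | CCCCCCCC(=O)C(OC)/C(Oc1cc(OC)cc(CCCCCCC)c1C(=O)OCc1ccccc1)=C\C(=O)CC(=O)OCc1ccccc1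
A4 | alternative 2 | benzyl 4-{2-[(benzyloxy)carbonyl]-3-heptyl-5-methoxyphenoxy}-2-heptyl-6-hydroxy-3-methoxybenzoate | CCCCCCCc1c(OC)c(Oc2cc(OC)cc(CCCCCCC)c2C(=O)OCc2ccccc2)cc(O)c1C(=O)OCc1ccccc1
A5 | alternative 3 | benzyl 6-(benzyloxy)-2-heptyl-3-methoxy-4-[(4-methoxy-2-oxo-2H-pyran-6-yl)oxy]benzoate | CCCCCCCc1c(OC)c(Oc2cc(OC)cc(=O)o2)cc(OCc2ccccc2)c1C(=O)OCc1ccccc1
A6 | alternative 3 | benzyl dec-2-ynoate | CCCCCCCC#CC(=O)OCc1ccccc1
A7 | alternative 3 | benzyl 6-(benzyloxy)-4-{2-[(benzyloxy)carbonyl]-3-heptyl-5-methoxyphenoxy}-2-heptyl-3-methoxybenzoate | CCCCCCCc1cc(OC)cc(Oc2cc(OCc3ccccc3)c(C(=O)OCc3ccccc3)c(CCCCCCC)c2OC)c1C(=O)OCc1ccccc1
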